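**Plan**

- Retrosynthesis: the two acetates and the C11–C12 bond (alkyl–alkenyl coupling) are cut first and C17 is taken back to a C8 oxygen; C5–C10 and C8–C9 are then cut together as one Diels–Alder transform; the open chain is cut at C4 (malonate alkylation), at C10–C20/C9–C11 (alkyne carbometalation) and at C6=C7 (cross-metathesis).
- Enabling feature: C9 and the quaternary C10 are neighbours in ring B with C11 cis to CH3-20, C8 is the only other functionalised carbon of ring B, and C4 is not stereogenic. An achiral (E)-3-methyl-2-enoyl imide tethered through C1–C4 to a C5–C8 dienyl acetate therefore holds the whole bicycle.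
- Forward: a C4 malonate carries both arms; the alkyne arm becomes the enoyl imide and the allyl arm the dienyl acetate; ring A (tether ring) and ring B (new cyclohexene) close in one step. C6=C7 is then saturated, C8 becomes the exocyclic methylene, C11 is joined to the C12–C15 diene, and the acetonide is exchanged for the acetates.
- Stereochemistry: C5, C9 and C10 (and the transient C8) are set in the cycloaddition, relative configuration by the E geometries and the endo chelate, absolute configuration by the (S,S)-tBu-box copper catalyst; the 12E alkene comes from syn-carboalumination of propargyl alcohol.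

Key step: step 8

Assumption: labdane numbering is used throughout (ring A = C1–C5 and C10, ring B = C5–C10, side chain C11–C16, C17 on C8, C18/C19 on C4, C20 on C10); the target is the ent-labdane (5S,9R,10S).
Assumption: the facial sense of the copper catalyst is taken from the square-planar chelate model known for acryloyl and crotonoyl imides; were it reversed for this substrate, the (R,R) ligand would be used with nothing else changed.

**Route**

Step 1
Reactants: 1 diethyl 2-allylmalonate; 2 5-iodopent-1-yne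
Product: 3 diethyl 2-allyl-2-(pent-4-yn-1-yl)malonate
Conditions: NaH, THF/DMF, 0 °C to 50 °C
Reagents that add atoms: none
Why: Malonate alkylation (SN2) of the sodium enolate with a primary iodide makes the future C4 quaternary and attaches the C3–C1/C10–C9 arm, the far less acidic alkyne C–H being left alone.

Step 2
Reactants: 3 diethyl 2-allyl-2-(pent-4-yn-1-yl)malonate
Product: 4 2-allyl-2-(pent-4-yn-1-yl)propane-1,3-diol
Conditions: LiAlH4, THF, 0 °C to rt; Fieser work-up
Reagents that add atoms: none
Why: Hydride reduction of both esters of a fully substituted malonate gives the 1,3-diol (future C18/C19) without touching the isolated alkene or alkyne.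

Step 3
Reactants: 4 2-allyl-2-(pent-4-yn-1-yl)propane-1,3-diol
Product: 5 5-allyl-2,2-dimethyl-5-(pent-4-yn-1-yl)-1,3-dioxane
Conditions: 2,2-dimethoxypropane, PPTS (cat.), CH2Cl2, rt
Reagents that add atoms: 2,2-dimethoxypropane COC(C)(C)OC
Why: Acid-catalysed transacetalisation closes the six-membered acetonide, which masks both hydroxyls as one compact group that tolerates bases, hydrides, organometallics and ylides.

Step 4
Reactants: 5 5-allyl-2,2-dimethyl-5-(pent-4-yn-1-yl)-1,3-dioxane
Product: 8 (2E)-6-(5-allyl-2,2-dimethyl-1,3-dioxan-5-yl)-3-methylhex-2-enoic acid, via alkenyldimethylalane 6 (not isolated), via lithium alkenylalanate 7 (not isolated)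
Conditions: Me3Al, Cp2ZrCl2 (0.2 equiv), CH2Cl2, 0 °C to rt; volatiles removed; n-BuLi, THF, −78 °C; CO2, −78 to 0 °C; cold aq. HCl to pH 3–4
Reagents that add atoms: trimethylaluminium C[Al](C)C; carbon dioxide O=C=O
Why: Negishi zirconium-catalysed carboalumination adds CH3 and Al syn across the terminal alkyne with CH3 on the internal carbon, and carboxylation of the derived alanate proceeds with retention, so the (E)-acid with CH3-20 cis to C11 should result while the monosubstituted alkene is not carbometalated by Cp2ZrCl2.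

Step 5
Reactants: 8 (2E)-6-(5-allyl-2,2-dimethyl-1,3-dioxan-5-yl)-3-methylhex-2-enoic acid; 9 oxazolidin-2-one
Product: 11 3-[(2E)-6-(5-allyl-2,2-dimethyl-1,3-dioxan-5-yl)-3-methylhex-2-enoyl]oxazolidin-2-one, via mixed pivalic anhydride 10 (not isolated)
Conditions: PivCl, Et3N, THF, −20 °C; then LiCl, 9, rt
Reagents that add atoms: none
Why: N-acylation of the oxazolidinone through the mixed pivalic anhydride (LiCl/Et3N protocol) is directed to the less hindered enoyl carbonyl and leaves the alkene geometry untouched.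

Step 6
Reactants: 11 3-[(2E)-6-(5-allyl-2,2-dimethyl-1,3-dioxan-5-yl)-3-methylhex-2-enoyl]oxazolidin-2-one; 12 (E)-but-2-enal
Product: 13 3-[(2E)-6-{2,2-dimethyl-5-[(2E)-4-oxobut-2-en-1-yl]-1,3-dioxan-5-yl}-3-methylhex-2-enoyl]oxazolidin-2-one
Conditions: 12 (5 equiv), second-generation Grubbs catalyst RuCl2(=CHPh)(H2IMes)(PCy3) (5 mol%), CH2Cl2, 40 °C
Reagents that add atoms: none
Why: Olefin cross-metathesis of the terminal alkene with an enal partner gives the (E)-enal (C6=C7, C8 aldehyde), the electron-poor trisubstituted enoyl alkene being inert to the ruthenium carbene.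

Step 7
Reactants: 13 3-[(2E)-6-{2,2-dimethyl-5-[(2E)-4-oxobut-2-en-1-yl]-1,3-dioxan-5-yl}-3-methylhex-2-enoyl]oxazolidin-2-one
Product: 14 (1E,3E)-4-{2,2-dimethyl-5-[(4E)-4-methyl-6-oxo-6-(2-oxooxazolidin-3-yl)hex-4-en-1-yl]-1,3-dioxan-5-yl}buta-1,3-dien-1-yl acetate
Conditions: Ac2O, Et3N, DMAP (0.2 equiv), THF, 50 °C
Reagents that add atoms: acetic anhydride CC(=O)OC(C)=O
Why: Deconjugative enol acetylation (γ-deprotonation at C5 and O-acetylation of the dienolate) gives the 1-acetoxy-1,3-diene, with C5=C6 forming E next to the quaternary C4 and the C7=C8 enol acetate expected mainly E, any (1Z) isomer, which cannot reach the s-cis diene, being removed by chromatography.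

Step 8
Reactants: 14 (1E,3E)-4-{2,2-dimethyl-5-[(4E)-4-methyl-6-oxo-6-(2-oxooxazolidin-3-yl)hex-4-en-1-yl]-1,3-dioxan-5-yl}buta-1,3-dien-1-yl acetate
Product: 15 3-[(5S,8R,9S,10R)-8-acetoxy-18,19-isopropylidenedioxy-12,13,14,15,16,17-hexanorlabd-6-en-11-oyl]oxazolidin-2-one
Conditions: [Cu((S,S)-tBu-box)](SbF6)2 (10 mol%), 4 Å MS, CH2Cl2, rt
Reagents that add atoms: none
Why: Proposed new method: bidentate chelation of the two imide carbonyls to square-planar divalent copper lowers the LUMO of the C9=C10 alkene and holds the enoyl unit s-cis (the C20 methyl cis to C11 excludes s-trans), so that the dienyl acetate can add in a concerted but asynchronous endo [4+2] with the C5–C10 bond leading; the closest known reaction type is the [Cu(tBu-box)](SbF6)2-catalysed intramolecular Diels–Alder reaction of β-monosubstituted trienoyl oxazolidinones, not yet shown for a β,β-disubstituted enoyl group that builds a quaternary carbon. Ring B is closed as the new cyclohexene of the cycloaddition and ring A as the six-membered tether ring of a type 1 (fused-mode) closure of a 1,7,9-decatriene, both through the C5–C10 and C8–C9 bonds. The C9/C10 relationship (C11 cis to CH3-20) is dictated by the (E)-enoyl geometry and the C5/C8 relationship by the (1E,3E)-diene geometry, each through suprafacial addition. The trans ring fusion at C5/C10 and the cis arrangement of C8-OAc and C11 follow from the endo placement of the chelated carbonyl, which sits trans to the tether on the dienophile. The absolute configuration is controlled by the (S,S) ligand, whose tert-butyl group next to the enoyl unit shields the Si face of C9 so that the diene adds to the C9 Re face and the (5S,9S,10R) ent-labdane series results. The step needs enantioface and endo selectivity together with enough reactivity at a trisubstituted dienophile, and these should be secured by the rigid chelate, by the geminally disubstituted C4 that favours the folded tether (reactive-rotamer effect) and by the matched polarity in which the diene terminus C5 remote from the acetoxy group bonds to the β-carbon C10.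

Step 9
Reactants: 15 3-[(5S,8R,9S,10R)-8-acetoxy-18,19-isopropylidenedioxy-12,13,14,15,16,17-hexanorlabd-6-en-11-oyl]oxazolidin-2-one
Product: 16 3-[(5S,8R,9S,10R)-8-acetoxy-18,19-isopropylidenedioxy-12,13,14,15,16,17-hexanorlabdan-11-oyl]oxazolidin-2-one
Conditions: H2 (1 atm), 5% Rh/Al2O3, EtOAc, rt
Reagents that add atoms: none
Why: Heterogeneous hydrogenation saturates the cis-disubstituted C6=C7 alkene without creating a stereocentre, rhodium being chosen because it is least prone to hydrogenolyse the allylic C8 acetate.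

Step 10
Reactants: 16 3-[(5S,8R,9S,10R)-8-acetoxy-18,19-isopropylidenedioxy-12,13,14,15,16,17-hexanorlabdan-11-oyl]oxazolidin-2-one
Product: 17 (5S,8R,9R,10R)-18,19-isopropylidenedioxy-12,13,14,15,16,17-hexanorlabdane-8,11-diol
Conditions: LiAlH4, THF, 0 °C to rt; Fieser work-up
Reagents that add atoms: none
Why: Hydride reduction converts the N-acyl oxazolidinone into the C11 primary alcohol and cleaves the C8 acetate under non-enolising conditions, so C9 keeps its configuration.

Step 11
Reactants: 17 (5S,8R,9R,10R)-18,19-isopropylidenedioxy-12,13,14,15,16,17-hexanorlabdane-8,11-diol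
Product: 18 (5S,8R,9R,10R)-11-(tert-butyldimethylsilyloxy)-18,19-isopropylidenedioxy-12,13,14,15,16,17-hexanorlabdan-8-ol
Conditions: TBSCl, imidazole, CH2Cl2, 0 °C
Reagents that add atoms: tert-butyldimethylsilyl chloride CC(C)(C)[Si](C)(C)Cl
Why: Silylation is selective for the primary C11 hydroxyl because the C8 hydroxyl is secondary, axial and 1,3-diaxial to CH3-20.

Step 12
Reactants: 18 (5S,8R,9R,10R)-11-(tert-butyldimethylsilyloxy)-18,19-isopropylidenedioxy-12,13,14,15,16,17-hexanorlabdan-8-ol
Product: 19 (5S,9R,10R)-11-(tert-butyldimethylsilyloxy)-18,19-isopropylidenedioxy-12,13,14,15,16,17-hexanorlabdan-8-one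
Conditions: Dess–Martin periodinane, pyridine, CH2Cl2, rt
Reagents that add atoms: none
Why: Dess–Martin oxidation of the strained axial alcohol gives the C8 ketone under buffered, non-basic conditions that avoid β-elimination of the silyloxy group, C9 already carrying its substituent in the thermodynamically preferred equatorial position.

Step 13
Reactants: 19 (5S,9R,10R)-11-(tert-butyldimethylsilyloxy)-18,19-isopropylidenedioxy-12,13,14,15,16,17-hexanorlabdan-8-one
Product: 20 (5S,9R,10R)-11-(tert-butyldimethylsilyloxy)-18,19-isopropylidenedioxy-12,13,14,15,16-pentanorlabd-8(17)-ene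
Conditions: Ph3PCH3Br, KHMDS, THF, 0 °C to rt
Reagents that add atoms: methyltriphenylphosphonium bromide (as its ylide) C[P+](c1ccccc1)(c1ccccc1)c1ccccc1.[Br-]
Why: Wittig methylenation of the C8 ketone installs C17 as the exocyclic alkene, a transformation well known for 8-oxo-drimanes and -labdanes, and any enolisation towards C9 can only return the stable equatorial epimer.

Step 14
Reactants: 20 (5S,9R,10R)-11-(tert-butyldimethylsilyloxy)-18,19-isopropylidenedioxy-12,13,14,15,16-pentanorlabd-8(17)-ene
Product: 21 (5S,9R,10R)-18,19-isopropylidenedioxy-12,13,14,15,16-pentanorlabd-8(17)-en-11-ol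
Conditions: TBAF, THF, rt
Reagents that add atoms: none
Why: Fluoride-induced desilylation frees the C11 alcohol without affecting the acetonide or the exocyclic alkene.

Step 15
Reactants: 21 (5S,9R,10R)-18,19-isopropylidenedioxy-12,13,14,15,16-pentanorlabd-8(17)-en-11-ol
Product: 22 (5S,9R,10R)-11-iodo-18,19-isopropylidenedioxy-12,13,14,15,16-pentanorlabd-8(17)-ene
Conditions: I2, PPh3, imidazole, CH2Cl2, 0 °C to rt
Reagents that add atoms: iodine II
Why: Appel iodination converts the primary homoallylic alcohol into the iodide by SN2 displacement of the alkoxyphosphonium at the non-stereogenic C11.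

Step 16
Reactants: 23 prop-2-yn-1-ol
Product: 25 (2E)-3-iodo-2-methylprop-2-en-1-ol, via alkenylalane alkoxide 24 (not isolated)
Conditions: Me3Al (3 equiv), Cp2ZrCl2 (0.25 equiv), CH2Cl2, 0 °C to rt; then I2, THF, −30 to 0 °C; aq. K2CO3
Reagents that add atoms: trimethylaluminium C[Al](C)C; iodine II
Why: Negishi carboalumination adds CH3 and Al syn with CH3 on the internal carbon, and iododealumination with retention fixes the (E) geometry of the future C12=C13 bond.

Step 17
Reactants: 25 (2E)-3-iodo-2-methylprop-2-en-1-ol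
Product: 26 (2E)-3-iodo-2-methylprop-2-enal
Conditions: MnO2, CH2Cl2, rt
Reagents that add atoms: none
Why: Activated MnO2 oxidises the allylic alcohol to the enal chemoselectively and without alkene isomerisation.

Step 18
Reactants: 26 (2E)-3-iodo-2-methylprop-2-enal
Product: 27 (1E)-1-iodo-2-methylbuta-1,3-diene
Conditions: Ph3PCH3Br, KHMDS, THF, −78 to 0 °C; kept as a concentrated solution
Reagents that add atoms: methyltriphenylphosphonium bromide (as its ylide) C[P+](c1ccccc1)(c1ccccc1)c1ccccc1.[Br-]
Why: Wittig methylenation of the aldehyde adds C15 and leaves the iodoalkene geometry untouched.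

Step 19
Reactants: 22 (5S,9R,10R)-11-iodo-18,19-isopropylidenedioxy-12,13,14,15,16-pentanorlabd-8(17)-ene; 27 (1E)-1-iodo-2-methylbuta-1,3-diene
Product: 29 (5S,9R,10S,12E)-18,19-isopropylidenedioxylabda-8(17),12,14-triene, via alkylzinc iodide 28 (not isolated)
Conditions: Zn dust (activated with BrCH2CH2Br/TMSCl), DMA, 50 °C; then 27, PdCl2(dppf) (5 mol%), THF, rt
Reagents that add atoms: none
Why: Negishi alkyl–alkenyl coupling: zinc insertion into the primary C–I bond gives an alkylzinc that transmetalates to the alkenylpalladium formed from 27 and zerovalent palladium, and reductive elimination forms C11–C12 with retention of the (E) geometry, dppf suppressing β-hydride elimination.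

Step 20
Reactants: 29 (5S,9R,10S,12E)-18,19-isopropylidenedioxylabda-8(17),12,14-triene
Product: 30 (5S,9R,10S,12E)-labda-8(17),12,14-triene-18,19-diol
Conditions: PPTS, MeOH, rt
Reagents that add atoms: none
Why: Mild acid-catalysed transacetalisation to methanol removes the acetonide under conditions too weak to isomerise the exocyclic alkene or the conjugated diene.

Step 21
Reactants: 30 (5S,9R,10S,12E)-labda-8(17),12,14-triene-18,19-diol
Product: 31 (5S,9R,10S,12E)-labda-8(17),12,14-triene-18,19-diyl diacetate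
Conditions: Ac2O, pyridine, DMAP (cat.), CH2Cl2, rt
Reagents that add atoms: acetic anhydride CC(=O)OC(C)=O
Why: DMAP-catalysed acetylation esterifies both primary neopentyl-type hydroxyls and gives the target without touching any stereocentre.

**Compound list**

1 | diethyl 2-allylmalonate | CCOC(=O)C(CC=C)C(=O)OCC | starting material
2 | 5-iodopent-1-yne | C#CCCCI | starting material
3 | diethyl 2-allyl-2-(pent-4-yn-1-yl)malonate | CCOC(=O)C(CC=C)(CCCC#C)C(=O)OCC | intermediate
4 | 2-allyl-2-(pent-4-yn-1-yl)propane-1,3-diol | OCC(CO)(CC=C)CCCC#C | intermediate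
5 | 5-allyl-2,2-dimethyl-5-(pent-4-yn-1-yl)-1,3-dioxane | C=CCC1(CCCC#C)COC(C)(C)OC1 | intermediate
6 | (E)-[5-(5-allyl-2,2-dimethyl-1,3-dioxan-5-yl)-2-methylpent-1-en-1-yl]dimethylalane | C[Al](C)/C=C(\C)CCCC1(CC=C)COC(C)(C)OC1 | intermediate
7 | lithium butyl[(E)-5-(5-allyl-2,2-dimethyl-1,3-dioxan-5-yl)-2-methylpent-1-en-1-yl]dimethylalanate | [Li+].CCCC[Al-](C)(C)/C=C(\C)CCCC1(CC=C)COC(C)(C)OC1 | intermediate
8 | (2E)-6-(5-allyl-2,2-dimethyl-1,3-dioxan-5-yl)-3-methylhex-2-enoic acid | OC(=O)/C=C(\C)CCCC1(CC=C)COC(C)(C)OC1 | intermediate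
9 | oxazolidin-2-one | O=C1NCCO1 | starting material
10 | (2E)-6-(5-allyl-2,2-dimethyl-1,3-dioxan-5-yl)-3-methylhex-2-enoic pivalic anhydride | CC(C)(C)C(=O)OC(=O)/C=C(\C)CCCC1(CC=C)COC(C)(C)OC1 | intermediate
11 | 3-[(2E)-6-(5-allyl-2,2-dimethyl-1,3-dioxan-5-yl)-3-methylhex-2-enoyl]oxazolidin-2-one | O=C1OCCN1C(=O)/C=C(\C)CCCC2(CC=C)COC(C)(C)OC2 | intermediate
12 | (E)-but-2-enal (crotonaldehyde) | C/C=C/C=O | starting material
13 | 3-[(2E)-6-{2,2-dimethyl-5-[(2E)-4-oxobut-2-en-1-yl]-1,3-dioxan-5-yl}-3-methylhex-2-enoyl]oxazolidin-2-one | O=C1OCCN1C(=O)/C=C(\C)CCCC2(C/C=C/C=O)COC(C)(C)OC2 | intermediate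
14 | (1E,3E)-4-{2,2-dimethyl-5-[(4E)-4-methyl-6-oxo-6-(2-oxooxazolidin-3-yl)hex-4-en-1-yl]-1,3-dioxan-5-yl}buta-1,3-dien-1-yl acetate (achiral cycloaddition precursor) | O=C1OCCN1C(=O)/C=C(\C)CCCC2(COC(C)(C)OC2)/C=C/C=C/OC(C)=O | intermediate
15 | 3-[(5S,8R,9S,10R)-8-acetoxy-18,19-isopropylidenedioxy-12,13,14,15,16,17-hexanorlabd-6-en-11-oyl]oxazolidin-2-one (trans-fused cycloadduct; H-5, H-8 and H-9 on one face; CH3-20, 8-OAc and C11 on the other; spiro acetonide at C4) | O=C1OCCN1C(=O)[C@@H]1[C@H](OC(C)=O)C=C[C@@H]2C3(COC(C)(C)OC3)CCC[C@@]12C | intermediate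
16 | 3-[(5S,8R,9S,10R)-8-acetoxy-18,19-isopropylidenedioxy-12,13,14,15,16,17-hexanorlabdan-11-oyl]oxazolidin-2-one | O=C1OCCN1C(=O)[C@@H]1[C@H](OC(C)=O)CC[C@@H]2C3(COC(C)(C)OC3)CCC[C@@]12C | intermediate
17 | (5S,8R,9R,10R)-18,19-isopropylidenedioxy-12,13,14,15,16,17-hexanorlabdane-8,11-diol | OC[C@@H]1[C@H](O)CC[C@@H]2C3(COC(C)(C)OC3)CCC[C@@]12C | intermediate
18 | (5S,8R,9R,10R)-11-(tert-butyldimethylsilyloxy)-18,19-isopropylidenedioxy-12,13,14,15,16,17-hexanorlabdan-8-ol | CC(C)(C)[Si](C)(C)OC[C@@H]1[C@H](O)CC[C@@H]2C3(COC(C)(C)OC3)CCC[C@@]12C | intermediate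
19 | (5S,9R,10R)-11-(tert-butyldimethylsilyloxy)-18,19-isopropylidenedioxy-12,13,14,15,16,17-hexanorlabdan-8-one | CC(C)(C)[Si](C)(C)OC[C@@H]1C(=O)CC[C@@H]2C3(COC(C)(C)OC3)CCC[C@@]12C | intermediate
20 | (5S,9R,10R)-11-(tert-butyldimethylsilyloxy)-18,19-isopropylidenedioxy-12,13,14,15,16-pentanorlabd-8(17)-ene | CC(C)(C)[Si](C)(C)OC[C@@H]1C(=C)CC[C@@H]2C3(COC(C)(C)OC3)CCC[C@@]12C | intermediate
21 | (5S,9R,10R)-18,19-isopropylidenedioxy-12,13,14,15,16-pentanorlabd-8(17)-en-11-ol | OC[C@@H]1C(=C)CC[C@@H]2C3(COC(C)(C)OC3)CCC[C@@]12C | intermediate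
22 | (5S,9R,10R)-11-iodo-18,19-isopropylidenedioxy-12,13,14,15,16-pentanorlabd-8(17)-ene | IC[C@@H]1C(=C)CC[C@@H]2C3(COC(C)(C)OC3)CCC[C@@]12C | intermediate
23 | prop-2-yn-1-ol | C#CCO | starting material
24 | dimethylaluminium (2E)-3-(dimethylalumanyl)-2-methylprop-2-en-1-olate | C[Al](C)/C=C(\C)CO[Al](C)C | intermediate
25 | (2E)-3-iodo-2-methylprop-2-en-1-ol | OC/C(C)=C/I | intermediate
26 | (2E)-3-iodo-2-methylprop-2-enal | O=C/C(C)=C/I | intermediate
27 | (1E)-1-iodo-2-methylbuta-1,3-diene | C=C/C(C)=C/I | intermediate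
28 | [(5S,9R,10R)-18,19-isopropylidenedioxy-12,13,14,15,16-pentanorlabd-8(17)-en-11-yl]zinc iodide | I[Zn]C[C@@H]1C(=C)CC[C@@H]2C3(COC(C)(C)OC3)CCC[C@@]12C | intermediate
29 | (5S,9R,10S,12E)-18,19-isopropylidenedioxylabda-8(17),12,14-triene | C=C/C(C)=C/C[C@@H]1C(=C)CC[C@@H]2C3(COC(C)(C)OC3)CCC[C@@]12C | intermediate
30 | (5S,9R,10S,12E)-labda-8(17),12,14-triene-18,19-diol | C=C/C(C)=C/C[C@@H]1C(=C)CC[C@@H]2C(CO)(CO)CCC[C@@]12C | intermediate
31 | (5S,9R,10S,12E)-labda-8(17),12,14-triene-18,19-diyl diacetate (ent-labdane series, CNP0129553.1) | C=C/C(C)=C/C[C@@H]1C(=C)CC[C@@H]2C(COC(C)=O)(COC(C)=O)CCC[C@@]12C | target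

**Step count**

Total: 21 steps. Longest linear sequence: 18 steps (steps 1–15 and 19–21); steps 16–18 make the dienyl iodide in a side branch.

**Steps most likely to fail, and fallbacks**

Step 8. The mild copper Lewis acid may not activate the β,β-disubstituted enoyl group at temperatures where the chelate still controls the face. Traces of acid may open the acetonide, and a non-chelated pathway may erode facial selectivity. The fallback uses known chemistry, the auxiliary-controlled, Me2AlCl-promoted intramolecular Diels–Alder reaction of a trienimide. It sets out from acid 8, whose mixed anhydride 10 is used to acylate (R)-4-benzyloxazolidin-2-one to the chiral allyl imide F1. Cross-metathesis with 12 as in step 6 gives the chiral enal F2, and enol acetylation as in step 7 gives the chiral trienimide F3. Me2AlCl (1.5 equiv, CH2Cl2, −30 °C) forms the cationic aluminium chelate, in which the benzyl group covers the C9 Si face, and the endo cycloaddition should give the auxiliary-bound cycloadduct F4; any minor diastereomer is removed by chromatography, so enantiopurity does not depend on the selectivity. LiAlH4 removes auxiliary and acetate to give the unsaturated diol F5, and hydrogenation over Rh/Al2O3 returns to the route at diol 17.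

Step 7. Deprotonation at a CH2 flanked by a quaternary carbon may be sluggish, or the enol acetate geometry at C7=C8 may be poorly controlled, so that much material ends as the (1Z) isomer that cannot cyclise. The fallback sets out from enal 13: acylal formation (Ac2O, LiBF4 cat.) gives the allylic 1,1-diacetate F6. Palladium-catalysed 1,4-elimination of acetic acid (Pd(PPh3)4, Et3N, THF, 60 °C) through the syn,syn acetoxy-π-allylpalladium intermediate should then set both alkenes E and return to the route at 14.

Step 19. Zinc insertion at the β-branched primary iodide may be slow, the alkylzinc may be protonated or undergo β-hydride elimination at palladium, and the volatile dienyl iodide may be lost. The fallback sets out from alcohol 21 and builds the chain by carbonyl olefination instead. Dess–Martin oxidation gives the C11 aldehyde F7. Wittig reaction with Ph3P=CHOMe gives the methyl enol ether F8. Hydrolysis with Hg(OAc)2 in aqueous THF followed by KI (near-neutral, sparing the acetonide) gives the homologated C12 aldehyde F9. The stabilised ylide Ph3P=C(CH3)CHO (toluene, 90 °C) gives the (E)-enal F10, and Ph3P=CH2 converts it into triene 29, where the route is rejoined.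

Further compounds
F1 | step 8 | (4R)-3-[(2E)-6-(5-allyl-2,2-dimethyl-1,3-dioxan-5-yl)-3-methylhex-2-enoyl]-4-benzyloxazolidin-2-one | O=C1OC[C@@H](Cc2ccccc2)N1C(=O)/C=C(\C)CCCC3(CC=C)COC(C)(C)OC3
F2 | step 8 | (4R)-4-benzyl-3-[(2E)-6-{2,2-dimethyl-5-[(2E)-4-oxobut-2-en-1-yl]-1,3-dioxan-5-yl}-3-methylhex-2-enoyl]oxazolidin-2-one | O=C1OC[C@@H](Cc2ccccc2)N1C(=O)/C=C(\C)CCCC3(C/C=C/C=O)COC(C)(C)OC3
F3 | step 8 | (1E,3E)-4-{5-[(4E)-6-[(4R)-4-benzyl-2-oxooxazolidin-3-yl]-4-methyl-6-oxohex-4-en-1-yl]-2,2-dimethyl-1,3-dioxan-5-yl}buta-1,3-dien-1-yl acetate | O=C1OC[C@@H](Cc2ccccc2)N1C(=O)/C=C(\C)CCCC3(COC(C)(C)OC3)/C=C/C=C/OC(C)=O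
F4 | step 8 | (4R)-4-benzyl analogue of cycloadduct 15, (5S,8R,9S,10R) | O=C1OC[C@@H](Cc2ccccc2)N1C(=O)[C@@H]3[C@H](OC(C)=O)C=C[C@@H]4C5(COC(C)(C)OC5)CCC[C@@]34C
F5 | step 8 | (5S,8R,9R,10R)-18,19-isopropylidenedioxy-12,13,14,15,16,17-hexanorlabd-6-ene-8,11-diol | OC[C@@H]1[C@H](O)C=C[C@@H]2C3(COC(C)(C)OC3)CCC[C@@]12C
F6 | step 7 | (2E)-4-{2,2-dimethyl-5-[(4E)-4-methyl-6-oxo-6-(2-oxooxazolidin-3-yl)hex-4-en-1-yl]-1,3-dioxan-5-yl}but-2-ene-1,1-diyl diacetate | O=C1OCCN1C(=O)/C=C(\C)CCCC2(C/C=C/C(OC(C)=O)OC(C)=O)COC(C)(C)OC2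
F7 | step 19 | (5S,9R,10R)-18,19-isopropylidenedioxy-12,13,14,15,16-pentanorlabd-8(17)-en-11-al | O=C[C@@H]1C(=C)CC[C@@H]2C3(COC(C)(C)OC3)CCC[C@@]12C
F8 | step 19 | (5S,9R,10R)-18,19-isopropylidenedioxy-12-methoxy-13,14,15,16-tetranorlabda-8(17),11-diene (E/Z mixture) | COC=C[C@@H]1C(=C)CC[C@@H]2C3(COC(C)(C)OC3)CCC[C@@]12C
F9 | step 19 | (5S,9R,10S)-18,19-isopropylidenedioxy-13,14,15,16-tetranorlabd-8(17)-en-12-al | O=CC[C@@H]1C(=C)CC[C@@H]2C3(COC(C)(C)OC3)CCC[C@@]12C
F10 | step 19 | (5S,9R,10S,12E)-18,19-isopropylidenedioxy-15-norlabda-8(17),12-dien-14-al | O=C/C(C)=C/C[C@@H]1C(=C)CC[C@@H]2C3(COC(C)(C)OC3)CCC[C@@]12C
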